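**Retrosynthetic overview**

1. Target 29 comes from enone 28 by palladium-mediated removal of both allyl groups, 28 from aldehyde 27 by a Wittig reaction, and 27 from diaryl ether 26 by acetal hydrolysis.
2. Key disconnection: in ring A of 26, C1(CO2R)–C2(OMe)–C3(CH(OAc)i-Bu)–C4(H) are C3–C4–C5–C6 of 2-pyrone 13, and C5(H)–C6(OAr) is the triple bond of ring B ethynyl ether 24. A [4+2] cycloaddition followed by loss of CO2 forms C1–C6 and C4–C5.
3. Pyrone 13 comes from lactonisation of a γ-hydroxymethylene (1-methoxyalkylidene)malonate, made from acylmalonate 7, which is assembled from (S)-β-silyloxy acid 4 and diallyl malonate 5. A Noyori hydrogenation sets the only stereocentre.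
4. Ynol ether 24 comes from dichlorovinyl ether 21, made from creosol 14 (ortho-formylation, demethylation, selective O-allylation) and trichloroethylene 19.
5. Ring order: the pyrone ring is closed in step 7 and ring A in step 16; ring B is bought as creosol.

Key step: step 16

Assumption: methyl 5-methyl-3-oxohexanoate is taken as purchasable. Acylmalonate 7 is drawn as its keto tautomer although it should be largely enolised, and enamine 9 is drawn without double-bond geometry because both isomers converge on 11.

**Pyrone fragment**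

Step 1
Reactants: 1 methyl 5-methyl-3-oxohexanoate
Product: 2 methyl (3S)-3-hydroxy-5-methylhexanoate
Conditions: H2 (30 atm), [RuCl(p-cymene)((S)-BINAP)]Cl (0.5 mol %), MeOH, 50 °C
Reagents that add atoms: none
Why: Noyori asymmetric hydrogenation of a β-keto ester, in which the ketone is reduced within a ruthenium chelate and the (S)-BINAP ligand should deliver hydrogen to the face that gives the 3S alcohol (the same sense in which (R)-BINAP gives (R)-3-hydroxybutanoate); this sets the only stereocentre of the target.

Step 2
Reactants: 2 methyl (3S)-3-hydroxy-5-methylhexanoate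
Product: 3 methyl (3S)-3-(tert-butyldimethylsilyloxy)-5-methylhexanoate
Conditions: TBSCl, imidazole, DMF, rt
Reagents that add atoms: tert-butyldimethylsilyl chloride, C[Si](C)(Cl)C(C)(C)C
Why: Standard silyl ether formation on a secondary alcohol; the silyl ether is chosen because silanolate is a poor leaving group toward β-elimination in steps 3 to 6 and because a free hydroxyl would later lactonise onto a malonate ester.

Step 3
Reactants: 3 methyl (3S)-3-(tert-butyldimethylsilyloxy)-5-methylhexanoate
Product: 4 (3S)-3-(tert-butyldimethylsilyloxy)-5-methylhexanoic acid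
Conditions: LiOH, THF/MeOH/H2O, 0 °C to rt; then 1 M HCl to pH 3 at 0 °C
Reagents that add atoms: lithium hydroxide, [Li+].[OH-]
Why: Saponification of a methyl ester, which should leave the secondary silyl ether and the stereocentre (not α to the carbonyl) unaffected.

Step 4
Reactants: 4 (3S)-3-(tert-butyldimethylsilyloxy)-5-methylhexanoic acid; 5 diallyl malonate
Product: 7 diallyl 2-[(3S)-3-(tert-butyldimethylsilyloxy)-5-methylhexanoyl]malonate, via acyl imidazole 6 (not isolated)
Conditions: 1,1'-carbonyldiimidazole, THF, rt; then 5, MgCl2, Et3N, MeCN, 0 °C to rt; cold dilute HCl work-up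
Reagents that add atoms: none
Why: Claisen-type C-acylation of the MgCl2/Et3N-derived malonate enolate by an acyl imidazole, driven by the stable chelate of the acidic tricarbonyl product.

Step 5
Reactants: 7 diallyl 2-[(3S)-3-(tert-butyldimethylsilyloxy)-5-methylhexanoyl]malonate
Product: 8 diallyl 2-[(3S)-3-(tert-butyldimethylsilyloxy)-1-methoxy-5-methylhexylidene]malonate
Conditions: Me3SiCHN2 (1.2 equiv), toluene/MeOH, 0 °C to rt
Reagents that add atoms: (trimethylsilyl)diazomethane, C[Si](C)(C)C=[N+]=[N-]
Why: O-methylation of a strongly acidic tricarbonyl enol by diazomethane released from Me3SiCHN2 and methanol, which should favour the enol ether over C-methylation and fixes the future C4 methoxy group before the ring is closed.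

Step 6
Reactants: 8 diallyl 2-[(3S)-3-(tert-butyldimethylsilyloxy)-1-methoxy-5-methylhexylidene]malonate
Product: 9 diallyl 2-[(3S)-3-(tert-butyldimethylsilyloxy)-2-(dimethylaminomethylidene)-1-methoxy-5-methylhexylidene]malonate
Conditions: N,N-dimethylformamide di-tert-butyl acetal (3 equiv), toluene, 85 °C
Reagents that add atoms: N,N-dimethylformamide di-tert-butyl acetal, CN(C)C(OC(C)(C)C)OC(C)(C)C
Why: Vinylogous aminomethylenation (amide acetal condensation) at the γ-methylene of the alkylidene malonate, the only acidic C–H position; this acetal releases only tert-butanol, so neither the enol ether nor the allyl esters should be exchanged.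

Step 7
Reactants: 9 diallyl 2-[(3S)-3-(tert-butyldimethylsilyloxy)-2-(dimethylaminomethylidene)-1-methoxy-5-methylhexylidene]malonate
Product: 11 allyl 5-[(1S)-1-(tert-butyldimethylsilyloxy)-3-methylbutyl]-4-methoxy-2-oxo-2H-pyran-3-carboxylate, via hydroxymethylene malonate 10 (not isolated)
Conditions: AcOH/H2O/THF, rt to 40 °C
Reagents that add atoms: water, O
Why: Acid hydrolysis of the enamine to the hydroxymethylene compound and 6-exo-trig enol lactonisation onto the cis allyl ester, the established route from aminodienyl malonates to 2-pyrone-3-carboxylates; any loss of the silyl group after ring closure would only anticipate step 8.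

Step 8
Reactants: 11 allyl 5-[(1S)-1-(tert-butyldimethylsilyloxy)-3-methylbutyl]-4-methoxy-2-oxo-2H-pyran-3-carboxylate
Product: 12 allyl 5-[(1S)-1-hydroxy-3-methylbutyl]-4-methoxy-2-oxo-2H-pyran-3-carboxylate
Conditions: HF·pyridine, pyridine, THF, 0 °C to rt
Reagents that add atoms: none
Why: Fluoride-mediated silyl ether cleavage under buffered, weakly acidic conditions that the base-sensitive pyrone and the allyl ester should tolerate; the C–O bond of the stereocentre is not touched.

Step 9
Reactants: 12 allyl 5-[(1S)-1-hydroxy-3-methylbutyl]-4-methoxy-2-oxo-2H-pyran-3-carboxylate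
Product: 13 allyl 5-[(1S)-1-acetoxy-3-methylbutyl]-4-methoxy-2-oxo-2H-pyran-3-carboxylate
Conditions: Ac2O, pyridine, DMAP (cat.), CH2Cl2, 0 °C
Reagents that add atoms: acetic anhydride, CC(=O)OC(C)=O
Why: DMAP-catalysed acetylation of a secondary alcohol, with retention because only the O–H bond reacts.

**Ring B fragment**

Step 10
Reactants: 14 creosol (2-methoxy-4-methylphenol)
Product: 16 2-hydroxy-3-methoxy-5-methylbenzaldehyde, via salicyl alcohol 15 (not isolated)
Conditions: MgCl2, Et3N, (CH2O)n, MeCN, reflux; dilute HCl work-up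
Reagents that add atoms: paraformaldehyde (as formaldehyde), C=O
Why: Casnati–Skattebøl ortho-formylation, in which the ArOMgCl phenoxide directs hydroxymethylation to the only free ortho position and a second formaldehyde oxidises the benzylic alkoxide by hydride transfer.

Step 11
Reactants: 16 2-hydroxy-3-methoxy-5-methylbenzaldehyde
Product: 17 2,3-dihydroxy-5-methylbenzaldehyde
Conditions: BBr3, CH2Cl2, −78 °C to 0 °C; H2O
Reagents that add atoms: none
Why: Lewis acid cleavage of an aryl methyl ether with BBr3, which the aldehyde tolerates and which the neighbouring phenol assists.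

Step 12
Reactants: 17 2,3-dihydroxy-5-methylbenzaldehyde
Product: 18 3-(allyloxy)-2-hydroxy-5-methylbenzaldehyde
Conditions: NaH (2.2 equiv), DMSO, rt; allyl bromide (1.0 equiv), rt; dilute HCl work-up
Reagents that add atoms: allyl bromide, C=CCBr
Why: Williamson etherification of the catechol dianion, in which the C2 phenoxide is delocalised into and chelated by the formyl group, so the more nucleophilic C3 phenoxide should take up the single equivalent of allyl bromide.

Step 13
Reactants: 18 3-(allyloxy)-2-hydroxy-5-methylbenzaldehyde; 19 trichloroethylene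
Product: 20 3-(allyloxy)-2-[(E)-1,2-dichlorovinyloxy]-5-methylbenzaldehyde
Conditions: K2CO3, DMF, 70 °C
Reagents that add atoms: none
Why: Base-mediated O-dichlorovinylation, in which K2CO3 converts trichloroethylene into dichloroacetylene and the phenoxide adds to it in anti fashion to give the E-1,2-dichlorovinyl ether.

Step 14
Reactants: 20 3-(allyloxy)-2-[(E)-1,2-dichlorovinyloxy]-5-methylbenzaldehyde
Product: 21 2-{3-(allyloxy)-2-[(E)-1,2-dichlorovinyloxy]-5-methylphenyl}-1,3-dioxolane
Conditions: ethylene glycol, p-TsOH·H2O (cat.), toluene, reflux, Dean–Stark trap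
Reagents that add atoms: ethylene glycol, OCCO
Why: Acid-catalysed acetalisation with azeotropic removal of water; the formyl group is no longer hydrogen-bonded to a phenol, and the electron-poor dichlorovinyl ether and the allyl ether are inert to p-TsOH.

Step 15
Reactants: 21 2-{3-(allyloxy)-2-[(E)-1,2-dichlorovinyloxy]-5-methylphenyl}-1,3-dioxolane
Product: 24 2-[3-(allyloxy)-2-(ethynyloxy)-5-methylphenyl]-1,3-dioxolane, via chloroethynyl ether 22 (not isolated), via lithium acetylide 23 (not isolated)
Conditions: n-BuLi (2.1 equiv), THF, −78 °C; then H2O, −78 °C to 0 °C; used at once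
Reagents that add atoms: none
Why: Dichlorovinyl ether to ynol ether conversion, in which n-BuLi removes the vinylic proton with β-elimination of chloride, a second equivalent performs chlorine–lithium exchange, and protonation of the acetylide gives the terminal ethynyl ether; at −78 °C the allyl ether and the dioxolane should not be attacked.

**Union and endgame**

Step 16
Reactants: 13 allyl 5-[(1S)-1-acetoxy-3-methylbutyl]-4-methoxy-2-oxo-2H-pyran-3-carboxylate; 24 2-[3-(allyloxy)-2-(ethynyloxy)-5-methylphenyl]-1,3-dioxolane (1.5 equiv)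
Product: 26 allyl 3-[(1S)-1-acetoxy-3-methylbutyl]-6-[2-(allyloxy)-6-(1,3-dioxolan-2-yl)-4-methylphenoxy]-2-methoxybenzoate, via bridged lactone 25 (not isolated)
Conditions: degassed toluene, BHT (cat.), 110–120 °C, sealed tube
Reagents that add atoms: none
Why: The diene C3=C4–C5=C6 of 13, whose LUMO is lowered by the C3 ester and the lactone carbonyl, should undergo an asynchronous inverse-electron-demand [4+2] cycloaddition with the electron-rich triple bond of 24, the terminal CH bonding to C6 ahead of the oxygen-bearing carbon bonding to C3, and the resulting 2-oxabicyclo[2.2.2]octadienone 25 should lose CO2 by retro-[4+2] to give the benzoate irreversibly. The closest known reaction type is the cycloaddition of 3-alkoxycarbonyl-2-pyrones with ynamines, ketene acetals and alkynes, which gives benzoates with extrusion of CO2. Ring A is closed by this intermolecular cycloaddition (C1–C6 and C4–C5 of ring A) followed by the cycloreversion, with no tether involved. No stereocentre is created in the product, the two facial diastereomers of 25 converge on the same arene, and the S centre is remote from the reacting atoms. The step needs regioselectivity, which is secured by the match of the largest ynol ether HOMO coefficient (terminal CH) with the most electrophilic and unhindered pyrone position C6, so the aryloxy carbon ends next to the ester carbon. The C4 methoxy group attenuates the electrophilicity of the pyrone, so heat and an excess of 24 are planned, at a temperature below that of aromatic Claisen rearrangement of the allyl aryl ether.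

Step 17
Reactants: 26 allyl 3-[(1S)-1-acetoxy-3-methylbutyl]-6-[2-(allyloxy)-6-(1,3-dioxolan-2-yl)-4-methylphenoxy]-2-methoxybenzoate
Product: 27 allyl 3-[(1S)-1-acetoxy-3-methylbutyl]-6-[2-(allyloxy)-6-formyl-4-methylphenoxy]-2-methoxybenzoate
Conditions: PPTS (cat.), acetone/H2O, 45 °C
Reagents that add atoms: water, O
Why: Acid-catalysed acetal hydrolysis under mild PPTS conditions, chosen so that the benzylic acetate (para to the aryloxy group and therefore prone to ionisation) and the allyl ester survive.

Step 18
Reactants: 27 allyl 3-[(1S)-1-acetoxy-3-methylbutyl]-6-[2-(allyloxy)-6-formyl-4-methylphenoxy]-2-methoxybenzoate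
Product: 28 allyl 3-[(1S)-1-acetoxy-3-methylbutyl]-6-{2-(allyloxy)-4-methyl-6-[(E)-3-oxobut-1-enyl]phenoxy}-2-methoxybenzoate
Conditions: Ph3P=CHC(O)CH3, toluene, 70 °C
Reagents that add atoms: 1-(triphenylphosphoranylidene)propan-2-one, CC(=O)C=P(c1ccccc1)(c1ccccc1)c1ccccc1
Why: Wittig reaction with a stabilised ylide, which should give the E-enone and leave the acetate and the esters alone.

Step 19
Reactants: 28 allyl 3-[(1S)-1-acetoxy-3-methylbutyl]-6-{2-(allyloxy)-4-methyl-6-[(E)-3-oxobut-1-enyl]phenoxy}-2-methoxybenzoate
Product: 29 3-[(1S)-1-acetoxy-3-methylbutyl]-6-{2-hydroxy-4-methyl-6-[(E)-3-oxobut-1-enyl]phenoxy}-2-methoxybenzoic acid (target)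
Conditions: Pd(PPh3)4 (5 mol %), N-methylaniline (6 equiv), THF, rt; pH 4 buffer work-up
Reagents that add atoms: none
Why: Tsuji–Trost-type deallylation, in which zerovalent palladium ionises both the allyl ester and the allyl aryl ether to π-allyl complexes that N-methylaniline captures, while the secondary acetate, the enone, the methyl ether and the stereocentre should be untouched at room temperature.

**Compound list**

1 | methyl 5-methyl-3-oxohexanoate | COC(=O)CC(=O)CC(C)C | starting material
2 | methyl (3S)-3-hydroxy-5-methylhexanoate | COC(=O)C[C@H](CC(C)C)O | intermediate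
3 | methyl (3S)-3-(tert-butyldimethylsilyloxy)-5-methylhexanoate | COC(=O)C[C@H](CC(C)C)O[Si](C)(C)C(C)(C)C | intermediate
4 | (3S)-3-(tert-butyldimethylsilyloxy)-5-methylhexanoic acid | OC(=O)C[C@H](CC(C)C)O[Si](C)(C)C(C)(C)C | intermediate
5 | diallyl malonate | C=CCOC(=O)CC(=O)OCC=C | starting material
6 | 1-[(3S)-3-(tert-butyldimethylsilyloxy)-5-methylhexanoyl]imidazole (acyl imidazole) | O=C(C[C@H](CC(C)C)O[Si](C)(C)C(C)(C)C)n1ccnc1 | intermediate
7 | diallyl 2-[(3S)-3-(tert-butyldimethylsilyloxy)-5-methylhexanoyl]malonate | C=CCOC(=O)C(C(=O)OCC=C)C(=O)C[C@H](CC(C)C)O[Si](C)(C)C(C)(C)C | intermediate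
8 | diallyl 2-[(3S)-3-(tert-butyldimethylsilyloxy)-1-methoxy-5-methylhexylidene]malonate | C=CCOC(=O)C(C(=O)OCC=C)=C(OC)C[C@H](CC(C)C)O[Si](C)(C)C(C)(C)C | intermediate
9 | diallyl 2-[(3S)-3-(tert-butyldimethylsilyloxy)-2-(dimethylaminomethylidene)-1-methoxy-5-methylhexylidene]malonate | C=CCOC(=O)C(C(=O)OCC=C)=C(OC)C(=CN(C)C)[C@H](CC(C)C)O[Si](C)(C)C(C)(C)C | intermediate
10 | diallyl 2-[(3S)-3-(tert-butyldimethylsilyloxy)-2-(hydroxymethylidene)-1-methoxy-5-methylhexylidene]malonate (hydroxymethylene malonate) | C=CCOC(=O)C(C(=O)OCC=C)=C(OC)C(=CO)[C@H](CC(C)C)O[Si](C)(C)C(C)(C)C | intermediate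
11 | allyl 5-[(1S)-1-(tert-butyldimethylsilyloxy)-3-methylbutyl]-4-methoxy-2-oxo-2H-pyran-3-carboxylate | C=CCOC(=O)C1=C(OC)C([C@H](CC(C)C)O[Si](C)(C)C(C)(C)C)=COC1=O | intermediate
12 | allyl 5-[(1S)-1-hydroxy-3-methylbutyl]-4-methoxy-2-oxo-2H-pyran-3-carboxylate | C=CCOC(=O)C1=C(OC)C([C@H](CC(C)C)O)=COC1=O | intermediate
13 | allyl 5-[(1S)-1-acetoxy-3-methylbutyl]-4-methoxy-2-oxo-2H-pyran-3-carboxylate | C=CCOC(=O)C1=C(OC)C([C@H](CC(C)C)OC(C)=O)=COC1=O | intermediate
14 | creosol (2-methoxy-4-methylphenol) | COc1cc(C)ccc1O | starting material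
15 | 2-(hydroxymethyl)-6-methoxy-4-methylphenol (salicyl alcohol) | COc1cc(C)cc(CO)c1O | intermediate
16 | 2-hydroxy-3-methoxy-5-methylbenzaldehyde | COc1cc(C)cc(C=O)c1O | intermediate
17 | 2,3-dihydroxy-5-methylbenzaldehyde | Cc1cc(O)c(O)c(C=O)c1 | intermediate
18 | 3-(allyloxy)-2-hydroxy-5-methylbenzaldehyde | C=CCOc1cc(C)cc(C=O)c1O | intermediate
19 | trichloroethylene | ClC=C(Cl)Cl | starting material
20 | 3-(allyloxy)-2-[(E)-1,2-dichlorovinyloxy]-5-methylbenzaldehyde | C=CCOc1cc(C)cc(C=O)c1O/C(Cl)=C\Cl | intermediate
21 | 2-{3-(allyloxy)-2-[(E)-1,2-dichlorovinyloxy]-5-methylphenyl}-1,3-dioxolane | C=CCOc1cc(C)cc(C2OCCO2)c1O/C(Cl)=C\Cl | intermediate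
22 | 2-[3-(allyloxy)-2-(chloroethynyloxy)-5-methylphenyl]-1,3-dioxolane (chloroethynyl ether) | C=CCOc1cc(C)cc(C2OCCO2)c1OC#CCl | intermediate
23 | {[2-(allyloxy)-6-(1,3-dioxolan-2-yl)-4-methylphenoxy]ethynyl}lithium (lithium acetylide) | C=CCOc1cc(C)cc(C2OCCO2)c1OC#C[Li] | intermediate
24 | 2-[3-(allyloxy)-2-(ethynyloxy)-5-methylphenyl]-1,3-dioxolane | C#COc1c(OCC=C)cc(C)cc1C1OCCO1 | intermediate
25 | allyl 7-[(1S)-1-acetoxy-3-methylbutyl]-5-[2-(allyloxy)-6-(1,3-dioxolan-2-yl)-4-methylphenoxy]-8-methoxy-3-oxo-2-oxabicyclo[2.2.2]octa-5,7-diene-4-carboxylate (bridged lactone, both bridgehead diastereomers) | C=CCOC(=O)C12C(=O)OC(C=C1Oc1c(OCC=C)cc(C)cc1C1OCCO1)C([C@H](CC(C)C)OC(C)=O)=C2OC | intermediate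
26 | allyl 3-[(1S)-1-acetoxy-3-methylbutyl]-6-[2-(allyloxy)-6-(1,3-dioxolan-2-yl)-4-methylphenoxy]-2-methoxybenzoate | COc1c([C@H](CC(C)C)OC(C)=O)ccc(Oc2c(OCC=C)cc(C)cc2C2OCCO2)c1C(=O)OCC=C | intermediate
27 | allyl 3-[(1S)-1-acetoxy-3-methylbutyl]-6-[2-(allyloxy)-6-formyl-4-methylphenoxy]-2-methoxybenzoate | COc1c([C@H](CC(C)C)OC(C)=O)ccc(Oc2c(OCC=C)cc(C)cc2C=O)c1C(=O)OCC=C | intermediate
28 | allyl 3-[(1S)-1-acetoxy-3-methylbutyl]-6-{2-(allyloxy)-4-methyl-6-[(E)-3-oxobut-1-enyl]phenoxy}-2-methoxybenzoate | COc1c([C@H](CC(C)C)OC(C)=O)ccc(Oc2c(OCC=C)cc(C)cc2/C=C/C(C)=O)c1C(=O)OCC=C | intermediate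
29 | 3-[(1S)-1-acetoxy-3-methylbutyl]-6-{2-hydroxy-4-methyl-6-[(E)-3-oxobut-1-enyl]phenoxy}-2-methoxybenzoic acid | COc1c([C@H](CC(C)C)OC(C)=O)ccc(Oc2c(O)cc(C)cc2/C=C/C(C)=O)c1C(=O)O | target

**Step count**

Total: 19 steps (pyrone fragment 9, ring B fragment 6, union and endgame 4).
Longest linear sequence: 13 steps (steps 1–9 and 16–19).

**Steps most likely to fail**

Step 16. The C4 methoxy group raises the pyrone LUMO, so the cycloaddition may be slower than thermal oligomerisation or hydration of the ynol ether. The fallback sets out from 13 and returns at 27, bypassing 24 and 26. Pyrone 13 is heated with 1,1-bis(trimethylsilyloxy)ethene, a far more nucleophilic ketene acetal (toluene, 80–110 °C). The same inverse-demand cycloaddition, loss of CO2 and elimination of trimethylsilanol, followed by mild aqueous work-up, should give the salicylate allyl 3-[(1S)-1-acetoxy-3-methylbutyl]-6-hydroxy-2-methoxybenzoate F1. Separately, commercial 2-fluoro-5-methylanisole is lithiated next to fluorine (s-BuLi, TMEDA, THF, −78 °C) and formylated with DMF to give 2-fluoro-3-methoxy-5-methylbenzaldehyde F2. Demethylation with BBr3 gives 2-fluoro-3-hydroxy-5-methylbenzaldehyde F3, and allyl bromide with K2CO3 gives 3-(allyloxy)-2-fluoro-5-methylbenzaldehyde F4. Nucleophilic aromatic substitution of the fluoride of F4, activated by the ortho formyl group, by the phenoxide of F1 (K2CO3, DMF, 80–90 °C) should give aldehyde 27 directly.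

Step 6. Condensation at the hindered γ-methylene may stall, and at the temperature needed an E1cB loss of silanolate from the dienolate could compete. The fallback sets out from 7 and returns at 11. Acylmalonate 7 is deprotonated twice (NaH, then LiN(i-Pr)2, THF, −78 °C) and the γ-carbon of the dianion is formylated with ethyl formate (Claisen formylation). Acidification with AcOH should let the hydroxymethylene triester lactonise to allyl 5-[(1S)-1-(tert-butyldimethylsilyloxy)-3-methylbutyl]-4-hydroxy-2-oxo-2H-pyran-3-carboxylate F5. O-methylation (Me3SiCHN2, toluene/MeOH) then gives 11, with chromatographic removal of any 2-methoxy-4-pyranone isomer.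

Step 15. The terminal aryl ynol ether may hydrate or oligomerise during work-up, concentration and chromatography, which would erode the material available for the key step. The fallback sets out from 21 and returns at 24. Lithium acetylide 23 is generated as in step 15 but quenched with Me3SiCl to give 2-{3-(allyloxy)-5-methyl-2-[(trimethylsilyl)ethynyloxy]phenyl}-1,3-dioxolane F6, a C-silyl ynol ether that should be stable to chromatography and storage. Immediately before the cycloaddition, the silyl cap is removed with Bu4NF (THF, −78 °C to 0 °C), and 24 is extracted into toluene and used as a solution without concentration.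

**Further compounds**

F1 | step 16 | allyl 3-[(1S)-1-acetoxy-3-methylbutyl]-6-hydroxy-2-methoxybenzoate | COc1c([C@H](CC(C)C)OC(C)=O)ccc(O)c1C(=O)OCC=C
F2 | step 16 | 2-fluoro-3-methoxy-5-methylbenzaldehyde | COc1cc(C)cc(C=O)c1F
F3 | step 16 | 2-fluoro-3-hydroxy-5-methylbenzaldehyde | Cc1cc(O)c(F)c(C=O)c1
F4 | step 16 | 3-(allyloxy)-2-fluoro-5-methylbenzaldehyde | C=CCOc1cc(C)cc(C=O)c1F
F5 | step 6 | allyl 5-[(1S)-1-(tert-butyldimethylsilyloxy)-3-methylbutyl]-4-hydroxy-2-oxo-2H-pyran-3-carboxylate | C=CCOC(=O)C1=C(O)C([C@H](CC(C)C)O[Si](C)(C)C(C)(C)C)=COC1=O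
F6 | step 15 | 2-{3-(allyloxy)-5-methyl-2-[(trimethylsilyl)ethynyloxy]phenyl}-1,3-dioxolane | C=CCOc1cc(C)cc(C2OCCO2)c1OC#C[Si](C)(C)C
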